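Remark on the chemistry: lignan numbering is used for the target and all intermediates (C7/C7′ benzylic carbons, C8/C8′ carbinol carbons at the ring fusion, C9/C9′ the oxygenated CH2 carbons or the carboxyl carbons they derive from). D-(−)-tartaric acid is the (2S,3S) acid.

## Analysis of the target

Prinsepiol (10) is a C2-symmetric furofuran lignan. Two tetrahydrofuran rings (ring A: C7–O–C9′–C8′–C8; ring B: C7′–O–C9–C8–C8′) are cis-fused through the C8–C8′ bond into a 3,7-dioxabicyclo[3.3.0]octane, and each ring carries a 4-hydroxy-3-methoxyphenyl group on its benzylic carbon. There are four stereocentres: two benzylic CH carbons (C7, C7′, both R) and two tertiary carbinol bridgeheads (C8, C8′, both S). The bridgehead hydroxyls are necessarily cis, and each aryl group is cis to the hydroxyl on the adjacent bridgehead, so both aryl groups and both hydroxyls lie on the convex face. The sensitive elements are the electron-rich benzylic C7–O ether bonds (they ionise under acid, can epimerise and can be hydrogenolysed), the vicinal di-tertiary diol (pinacol-type rearrangement, glycol cleavage) and the free phenols. The difficulty is the pair of adjacent, fully substituted, oxygenated carbons, each of which must be set relative to a benzylic stereocentre; there is no C–H at the ring fusion on which the usual furofuran enolate logic could operate. The route rests on the chain C9–C8(OH)–C8′(OH)–C9′: it is the four-carbon skeleton of D-tartaric acid, with the carboxyl carbons reduced to CH2 and each carbinol hydrogen replaced, in the same spatial position, by an ArCH(O) unit.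

## Retrosynthetic reasoning

10 ⇒ 9. The phenols are masked as benzyl ethers, so the last operation is a debenzylation of 9. Benzyl ethers are chosen because they survive strong amide base, hydride reduction, sulfonylation and warm pyridine.

9 ⇒ 8 ⇒ 7. The two ring bonds O–C9 and O–C9′ are cut, not the benzylic C7–O bonds. The benzylic C–O bonds are then made once (as carbinols) and never broken, so C7 and C7′ pass unchanged into the bicycle. Cutting at C7–O instead would mean closing through benzylic cations; the C7 configuration would then be decided in the closure, and since epimeric furofurans are close in energy, equilibration cannot be counted on to deliver one isomer. The forward reaction needs the two primary hydroxyls of hexaol 7 to be converted selectively into sulfonates (8), and each benzylic hydroxyl to displace the sulfonate of the other half in a five-membered closure. This has to happen without alkoxide formation, because an alkoxide on the adjacent tertiary carbinol would close a three-membered ring instead.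

7 ⇒ 6. Each CH2OH/tertiary OH pair of 7 is the reduced form of an α-hydroxy acid. In 6 that unit is held as a 2-tert-butyl-1,3-dioxolan-4-one, so a single hydride reduction lowers C9/C9′ to the alcohol level and removes both acetals. No stereocentre is touched.

6 ⇒ 5 ⇒ 3 + 4. The C7–C8 and C7′–C8′ bonds are cut; each is the bond of a β-hydroxy carbonyl (aldol) retron. These are the only C–C bonds whose cleavage leaves a symmetrical four-carbon core with both oxygenated carbons intact, and it returns the aryl part as the commercial aldehyde 4. The gain is convergence and two-directional use of symmetry: two C–C bonds and all four stereocentres arise in one operation from the bis-dioxolanone 3. The forward reaction has to replace each C8–H by the aldehyde carbon with retention (entry trans to the tert-butyl group of the same ring), give the R carbinol through a closed transition state, and be faster than β-elimination of the enolate.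

3 ⇒ 1 + 2. The four acetal C–O bonds are cut. The bis-dioxolanone 3 is the double pivalaldehyde acetal of D-tartaric acid 1, reached in one step from 1 and pivalaldehyde 2, so the risk of the route is concentrated in the aldol step.

## Alternatives that were turned down

Alternative 1: The tertiary C8–O bonds and the ring C7–O bonds are traced back to the two alkenes of the achiral (E,E)-diene diol A1, which would come from 4 and a succinic diester by twofold Stobbe condensation and hydride reduction.
- Forward key step: a twofold Sharpless asymmetric epoxidation of the two allylic alcohol units of A1 gives bis-epoxide A2 and sets all four stereocentres. Each CH2OH then has to open the epoxide of the other half at the benzylic carbon with inversion (5-endo), which creates the tertiary hydroxyls and both rings.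
- For: absolute configuration comes from a catalyst and achiral material, the double epoxidation enriches the C2 product, and little remains after the key step.
- Against: the epoxides of A2 are p-alkoxystyrene oxides. They ionise easily under the tetravalent titanium Lewis acid of the epoxidation itself, and the later 5-endo closure needs the very activation that promotes ionisation. Clean inversion at C7 is then not assured, and an SN1 path scrambles the benzylic centres. The crowded, cross-conjugated diene is also a slow epoxidation substrate.
- Comparison: Alternative 1 is stronger in using catalytic rather than stoichiometric chirality and in avoiding strong base. The chosen route offers a benzylic carbon that is never an electrophile after its C–O bond is formed, and a C8 configuration that is bought, not induced.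

Alternative 2: The C8–C9 and C8′–C9′ bonds and the two lactone C–O bonds are cut, so that both CH2 carbons come from CO. The precursor is the (E)-diiodo-ene-diol A3.
- Forward key step: Pd(PPh3)4 under CO turns each C–I bond into an acyl palladium that is trapped by the cis carbinol, giving the fused bis-butenolide A4. The C8=C8′ alkene must then be cis-dihydroxylated and both lactone carbonyls reduced to CH2.
- For: both rings and two C–C bonds are made in one operation from a simple C1 source; in ring construction per step it is clearly stronger than the chosen route, whose key step closes no ring.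
- Against: in C2-symmetric A4 both aryl groups sit on one face of the flat bicycle, and the target needs both hydroxyls on that same face, so the dihydroxylation would have to take the hindered face. The alkene is tetrasubstituted, doubly acylated and at the fusion of two five-membered rings, hence slow with electrophilic oxidants. The C7–H of A4 is benzylic and γ to a butenolide carbonyl, so base (needed in the carbonylation) can epimerise it through an aromatic 2-oxidofuran. A lactone-to-ether reduction next to benzylic ethers still follows.
- Comparison: the chosen route sets the aryl/hydroxyl cis relation directly, through retention at C8 and the aldol topicity, instead of against the substrate bias.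

Alternative 3: The C8–C8′ bond is cut, giving the eight-membered diketone A5.
- Forward key step: SmI2 reduces both ketones and the ketyl carbons couple across the ring to give A6, which is identical with compound 9.
- For: the key step delivers the complete protected skeleton, the cis-diol and the cis ring fusion at once, and only debenzylation remains; in step economy after the key step it is stronger than the chosen route.
- Against: each benzylic stereocentre of A5 is α to a ketone and carries an aryl and an alkoxy group, so it is highly epimerisable. Building the eight-membered ring by head-to-tail double etherification competes with oligomerisation. α-Alkoxy ketones undergo reductive C–O cleavage with SmI2, and each ketone of A5 has two α-oxygens, so ring opening competes with coupling. Whether the aryl groups end up cis to the new hydroxyls depends on the ring conformer and is not obviously controlled.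
- Comparison: the chosen route accepts four steps after its key step, but its precursor is made in one step and contains no configurationally labile benzylic ketone.

Key step: step 2

## Route

Step 1
Reactants: 1 D-(−)-tartaric acid, (2S,3S)-2,3-dihydroxybutanedioic acid; 2 pivalaldehyde
Product: 3 (2S,2′S,4S,4′S)-2,2′-di-tert-butyl-4,4′-bi(1,3-dioxolane)-5,5′-dione (cis,cis bis-dioxolanone; each tert-butyl group cis to the other ring)
Conditions: 2 (4 equiv), p-TsOH·H2O (cat.), H2SO4 (cat.), pentane, reflux, Dean–Stark; crystallisation
Reagents that add atoms: none
Why: Acid-catalysed acetalisation of both α-hydroxy acid units (dioxolanone formation) is driven by azeotropic removal of water; the C8–O bonds are not broken, so the S,S centres of 1 are kept. The new acetal carbons are set under thermodynamic control, which favours tert-butyl cis to the substituent on the neighbouring ring carbon, and the C2-symmetric cis,cis isomer should be obtained pure by crystallisation.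

Step 2
Reactants: 3 (2S,2′S,4S,4′S)-2,2′-di-tert-butyl-4,4′-bi(1,3-dioxolane)-5,5′-dione; 4 4-benzyloxy-3-methoxybenzaldehyde
Product: 6 (2S,2′S,4S,4′S)-4,4′-bis[(R)-(4-benzyloxy-3-methoxyphenyl)(hydroxy)methyl]-2,2′-di-tert-butyl-4,4′-bi(1,3-dioxolane)-5,5′-dione, via mono-aldol adduct 5 (not isolated)
Conditions: 3 + 4 (2.5 equiv), THF, −78 °C; LiN(SiMe3)2 (2.4 equiv) added slowly; AcOH, −78 °C
Reagents that add atoms: none
Why: This is a twofold directed aldol addition of lithium ester enolates: LiN(SiMe3)2 removes the C8–H of one dioxolanone ring of 3, the enolate (geometry fixed by the ring, the C8′ branch cis to OLi) adds to the carbonyl group of 4 to give the lithium alkoxide of 5, and the same events on the second ring form the C7′–C8′ bond; two C–C bonds and four stereocentres are made and no ring is closed. The closest known reaction type is the aldol addition of 2-tert-butyl-1,3-dioxolan-4-one lithium enolates (acetals of α-hydroxy acids) to aldehydes with self-regeneration of the stereocentre. C8 and C8′ are controlled by the acetal stereocentres: in each planar enolate the tert-butyl group blocks one face, so 4 enters trans to it, into the site of the hydrogen that was removed, which is net retention and keeps the S,S configuration of 1. C7 and C7′ are controlled by a closed, lithium-bridged chair (Zimmerman–Traxler) transition state with the aryl group equatorial; because the ring oxygen on C8 is trans to OLi, the new hydroxyl ends up anti to that oxygen and the carbinols should be R. The step needs facial selectivity (secured by the tert-butyl groups), simple diastereoselectivity (secured only by the chair preference and therefore the weaker control) and chemoselectivity for addition over β-elimination of the acetal oxygen of the neighbouring ring and over acyl transfer of the first alkoxide to the neighbouring lactone carbonyl. The substrate does not prevent these two side reactions, so each enolate is generated at −78 °C in the presence of the non-enolisable aldehyde, which captures it at once, and the mixture is protonated cold. The second enolisation takes place on a ring that still carries its own acetal stereocentre, so it is controlled like the first and should lead to C2-symmetric 6.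

Step 3
Reactants: 6 (2S,2′S,4S,4′S)-4,4′-bis[(R)-(4-benzyloxy-3-methoxyphenyl)(hydroxy)methyl]-2,2′-di-tert-butyl-4,4′-bi(1,3-dioxolane)-5,5′-dione
Product: 7 (1R,2S,3S,4R)-1,4-bis(4-benzyloxy-3-methoxyphenyl)-2,3-bis(hydroxymethyl)butane-1,2,3,4-tetrol
Conditions: LiAlH4 (excess), THF, 0 °C → rt; H2O, aq. NaOH
Reagents that add atoms: none
Why: Hydride reduction of the two lactone carbonyls takes C9 and C9′ to the primary alcohol level; the hemiacetals set free collapse to pivalaldehyde, which is reduced in turn, so both tertiary hydroxyls are unveiled in the same operation. No stereocentre is touched and aryl benzyl ethers are inert to LiAlH4.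

Step 4
Reactants: 7 (1R,2S,3S,4R)-1,4-bis(4-benzyloxy-3-methoxyphenyl)-2,3-bis(hydroxymethyl)butane-1,2,3,4-tetrol
Product: 8 (1R,2S,3S,4R)-1,4-bis(4-benzyloxy-3-methoxyphenyl)-2,3-bis[(4-methylbenzenesulfonyloxy)methyl]butane-1,2,3,4-tetrol
Conditions: TsCl (2.1 equiv), Bu2SnO (5 mol %), Et3N, CH2Cl2, 0 °C
Reagents that add atoms: p-toluenesulfonyl chloride, Cc1ccc(S(=O)(=O)Cl)cc1
Why: Stannylene-mediated regioselective sulfonylation: Bu2SnO forms a stannylene acetal across each primary/tertiary 1,2-diol and activates the primary oxygen, while the hindered benzylic and tertiary hydroxyls should stay free. Both primary hydroxyls are sulfonylated cold, before any ring closure, so that no free primary hydroxyl remains to compete as a nucleophile.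

Step 5
Reactants: 8 (1R,2S,3S,4R)-1,4-bis(4-benzyloxy-3-methoxyphenyl)-2,3-bis[(4-methylbenzenesulfonyloxy)methyl]butane-1,2,3,4-tetrol
Product: 9 4,4′-di-O-benzylprinsepiol, (1S,2R,5S,6R)-2,6-bis(4-benzyloxy-3-methoxyphenyl)-3,7-dioxabicyclo[3.3.0]octane-1,5-diol
Conditions: pyridine, 70 °C
Reagents that add atoms: none
Why: Twofold intramolecular Williamson-type etherification (5-exo-tet SN2): each neutral benzylic hydroxyl displaces the sulfonate on the CH2 group of the other half, so the C7–O bonds are not broken and C7/C7′ are retained; the S,S diol can only give the cis-fused bicycle. Under these weakly basic conditions no alkoxide is formed, so closure of the adjacent tertiary hydroxyl to a three-membered ring should not compete, and four-membered closures are much slower than the five-membered one.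

Step 6
Reactants: 9 4,4′-di-O-benzylprinsepiol
Product: 10 prinsepiol, (1S,2R,5S,6R)-2,6-bis(4-hydroxy-3-methoxyphenyl)-3,7-dioxabicyclo[3.3.0]octane-1,5-diol
Conditions: H2 (1 atm), 10% Pd/C, EtOAc, rt, stopped after uptake of 2 equiv
Reagents that add atoms: none
Why: Catalytic hydrogenolysis of the two aryl benzyl ethers; these cleave faster than the ring benzylic C–O bonds, which are dialkyl-type ethers shielded by the adjacent quaternary carbinol carbons, provided the solvent is neutral and the reaction is stopped at the calculated uptake.

## Compound list

1 | D-(−)-tartaric acid, (2S,3S)-2,3-dihydroxybutanedioic acid | OC(=O)[C@@H](O)[C@H](O)C(=O)O | starting material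
2 | pivalaldehyde (2,2-dimethylpropanal) | CC(C)(C)C=O | starting material
3 | (2S,2′S,4S,4′S)-2,2′-di-tert-butyl-4,4′-bi(1,3-dioxolane)-5,5′-dione | O=C1O[C@@H](C(C)(C)C)O[C@H]1[C@@H]1O[C@H](C(C)(C)C)OC1=O | intermediate
4 | 4-benzyloxy-3-methoxybenzaldehyde | COc1cc(C=O)ccc1OCc1ccccc1 | starting material
5 | (2S,2′S,4S,4′S)-4-[(R)-(4-benzyloxy-3-methoxyphenyl)(hydroxy)methyl]-2,2′-di-tert-butyl-4,4′-bi(1,3-dioxolane)-5,5′-dione (mono-aldol adduct, formed as its lithium alkoxide) | COc1cc([C@@H](O)[C@]2(O[C@H](C(C)(C)C)OC2=O)[C@@H]2O[C@H](C(C)(C)C)OC2=O)ccc1OCc1ccccc1 | intermediate
6 | (2S,2′S,4S,4′S)-4,4′-bis[(R)-(4-benzyloxy-3-methoxyphenyl)(hydroxy)methyl]-2,2′-di-tert-butyl-4,4′-bi(1,3-dioxolane)-5,5′-dione | COc1cc([C@@H](O)[C@]2(O[C@H](C(C)(C)C)OC2=O)[C@@]2(O[C@H](C(C)(C)C)OC2=O)[C@H](O)c2ccc(OCc3ccccc3)c(OC)c2)ccc1OCc1ccccc1 | intermediate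
7 | (1R,2S,3S,4R)-1,4-bis(4-benzyloxy-3-methoxyphenyl)-2,3-bis(hydroxymethyl)butane-1,2,3,4-tetrol | COc1cc([C@@H](O)[C@](CO)(O)[C@@](CO)(O)[C@H](O)c2ccc(OCc3ccccc3)c(OC)c2)ccc1OCc1ccccc1 | intermediate
8 | (1R,2S,3S,4R)-1,4-bis(4-benzyloxy-3-methoxyphenyl)-2,3-bis[(4-methylbenzenesulfonyloxy)methyl]butane-1,2,3,4-tetrol | COc1cc([C@@H](O)[C@](COS(=O)(=O)c2ccc(C)cc2)(O)[C@@](COS(=O)(=O)c2ccc(C)cc2)(O)[C@H](O)c2ccc(OCc3ccccc3)c(OC)c2)ccc1OCc1ccccc1 | intermediate
9 | 4,4′-di-O-benzylprinsepiol, (1S,2R,5S,6R)-2,6-bis(4-benzyloxy-3-methoxyphenyl)-3,7-dioxabicyclo[3.3.0]octane-1,5-diol | COc1cc([C@H]2OC[C@]3(O)[C@@H](c4ccc(OCc5ccccc5)c(OC)c4)OC[C@]23O)ccc1OCc1ccccc1 | intermediate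
10 | prinsepiol, (1S,2R,5S,6R)-2,6-bis(4-hydroxy-3-methoxyphenyl)-3,7-dioxabicyclo[3.3.0]octane-1,5-diol | COc1cc([C@H]2OC[C@]3(O)[C@@H](c4ccc(O)c(OC)c4)OC[C@]23O)ccc1O | target

## Step count and least certain steps

Total step count: 6. Longest linear sequence: 6 steps (from 1); aldehyde 4 is commercial.

**Step 2 (key step).** The most likely failure is loss of the enolate before it adds. Its β-carbon carries the acetal oxygen of the neighbouring ring, and an E1cB elimination, helped by release of pivalaldehyde and a carboxylate, is stereoelectronically open because that C–O bond can align with the enolate π-system. Two further drains are acyl transfer of the first lithium alkoxide onto the neighbouring lactone carbonyl, which would open the second ring before it is enolised, and 1,2-addition of the amide base to the aldehyde. Independently, the chair preference may give only modest selectivity at C7/C7′, because the pseudo-axial position is taken by the bulky C8′ branch.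
Fallback (sets out from 3, returns at 6): each enolate is trapped as it forms, by adding LiN(SiMe3)2 to 3 and Me3SiCl in THF at −100 °C, to give (2S,2′S)-2,2′-di-tert-butyl-5,5′-bis(trimethylsilyloxy)-4,4′-bi(1,3-dioxole) F2. Once the first ring is silylated the second enolate has no β-leaving group on a saturated carbon. F2 is then combined with 4 in a Mukaiyama aldol addition (BF3·OEt2, CH2Cl2, −78 °C, hydrolytic work-up) to give 6. Facial selectivity is still set by the tert-butyl groups; the carbinol configuration then comes from an open transition state and the epimers may have to be separated.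

**Step 1.** The most likely failure is incomplete acetalisation of the diacid, which is insoluble in pentane, together with equilibration to mixtures of acetal epimers, or bridging of the two hydroxyls by one aldehyde instead of closure onto the carboxyl groups.
Fallback (sets out from 1, returns at 3): 1 is persilylated (Me3SiCl, Et3N, CH2Cl2) to bis(trimethylsilyl) (2S,3S)-2,3-bis(trimethylsilyloxy)butanedioate F1, which is soluble. F1 is acetalised with 2 under Me3SiOTf catalysis at −25 °C, a kinetically controlled, cis-selective closure of each silyl ether/silyl ester pair that should give 3.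

**Step 5.** The most likely failure is slow displacement at the neopentyl-type CH2 sulfonate by a hindered secondary hydroxyl. If harsher or more basic conditions are then used, closure by the adjacent tertiary hydroxyl to a three-membered ring takes over. Any primary hydroxyl left unsulfonylated in step 4 would close a ring between the two CH2 groups instead.
Fallback (sets out from 7, returns at 9; no new compound, F0): acid-catalysed cyclodehydration of 7 (camphorsulfonic acid cat., CH2Cl2, 4 Å sieves, 0 °C → rt). The electron-rich benzylic carbinols ionise and each primary hydroxyl captures the cation of the other half (5-exo-trig). The C7/C7′ configuration is then set in the closure and no longer inherited from step 2; because epimeric furofurans are close in energy, separation of benzylic epimers must be expected.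

**Step 6.** The most likely failure is over-reduction: the ring C7–O bonds are benzylic ethers too, and their hydrogenolysis would open the bicycle.
Fallback (sets out from 3, returns at 10): the phenols are carried as allyl ethers and no hydrogen is used. Compound 3 and 4-allyloxy-3-methoxybenzaldehyde F3 under the conditions of step 2 give the bis-allyl aldol adduct F4. Reduction as in step 3 gives the bis-allyl hexaol F5, sulfonylation as in step 4 the bis-allyl bis-tosylate F6, and closure as in step 5 4,4′-di-O-allylprinsepiol F7. Pd(PPh3)4 (a zerovalent palladium catalyst) with morpholine in THF at rt then transfers the allyl groups to the amine and releases 10.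

## Further compounds

F1 | step 1 | bis(trimethylsilyl) (2S,3S)-2,3-bis(trimethylsilyloxy)butanedioate | C[Si](C)(C)OC(=O)[C@@H](O[Si](C)(C)C)[C@H](O[Si](C)(C)C)C(=O)O[Si](C)(C)C
F2 | step 2 | (2S,2′S)-2,2′-di-tert-butyl-5,5′-bis(trimethylsilyloxy)-4,4′-bi(1,3-dioxole) | C[Si](C)(C)OC1=C(C2=C(O[Si](C)(C)C)O[C@@H](C(C)(C)C)O2)O[C@H](C(C)(C)C)O1
F0 | step 5 | none | none
F3 | step 6 | 4-allyloxy-3-methoxybenzaldehyde | COc1cc(C=O)ccc1OCC=C
F4 | step 6 | (2S,2′S,4S,4′S)-4,4′-bis[(R)-(4-allyloxy-3-methoxyphenyl)(hydroxy)methyl]-2,2′-di-tert-butyl-4,4′-bi(1,3-dioxolane)-5,5′-dione | COc1cc([C@@H](O)[C@]2(O[C@H](C(C)(C)C)OC2=O)[C@@]2(O[C@H](C(C)(C)C)OC2=O)[C@H](O)c2ccc(OCC=C)c(OC)c2)ccc1OCC=C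
F5 | step 6 | (1R,2S,3S,4R)-1,4-bis(4-allyloxy-3-methoxyphenyl)-2,3-bis(hydroxymethyl)butane-1,2,3,4-tetrol | COc1cc([C@@H](O)[C@](CO)(O)[C@@](CO)(O)[C@H](O)c2ccc(OCC=C)c(OC)c2)ccc1OCC=C
F6 | step 6 | (1R,2S,3S,4R)-1,4-bis(4-allyloxy-3-methoxyphenyl)-2,3-bis[(4-methylbenzenesulfonyloxy)methyl]butane-1,2,3,4-tetrol | COc1cc([C@@H](O)[C@](COS(=O)(=O)c2ccc(C)cc2)(O)[C@@](COS(=O)(=O)c2ccc(C)cc2)(O)[C@H](O)c2ccc(OCC=C)c(OC)c2)ccc1OCC=C
F7 | step 6 | 4,4′-di-O-allylprinsepiol, (1S,2R,5S,6R)-2,6-bis(4-allyloxy-3-methoxyphenyl)-3,7-dioxabicyclo[3.3.0]octane-1,5-diol | COc1cc([C@H]2OC[C@]3(O)[C@@H](c4ccc(OCC=C)c(OC)c4)OC[C@]23O)ccc1OCC=C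
A1 | alternative 1 | (2E,3E)-2,3-bis[(4-benzyloxy-3-methoxyphenyl)methylidene]butane-1,4-diol | COc1cc(/C=C(/CO)C(/CO)=C\c2ccc(OCc3ccccc3)c(OC)c2)ccc1OCc1ccccc1
A2 | alternative 1 | (2S,2′S,3S,3′S)-3,3′-bis(4-benzyloxy-3-methoxyphenyl)-2,2′-bioxirane-2,2′-dimethanol | COc1cc([C@@H]2O[C@]2(CO)[C@@]2(CO)O[C@H]2c2ccc(OCc3ccccc3)c(OC)c2)ccc1OCc1ccccc1
A3 | alternative 2 | (1R,2E,4R)-1,4-bis(4-benzyloxy-3-methoxyphenyl)-2,3-diiodobut-2-ene-1,4-diol | COc1cc([C@@H](O)/C(I)=C(\I)[C@H](O)c2ccc(OCc3ccccc3)c(OC)c2)ccc1OCc1ccccc1
A4 | alternative 2 | (3R,6R)-3,6-bis(4-benzyloxy-3-methoxyphenyl)-3,6-dihydro-1H,4H-furo[3,4-c]furan-1,4-dione | COc1cc([C@H]2OC(=O)C3=C2C(=O)O[C@@H]3c2ccc(OCc3ccccc3)c(OC)c2)ccc1OCc1ccccc1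
A5 | alternative 3 | (2R,6R)-2,6-bis(4-benzyloxy-3-methoxyphenyl)-1,5-dioxocane-3,7-dione | COc1cc([C@H]2OCC(=O)[C@@H](c3ccc(OCc4ccccc4)c(OC)c3)OCC2=O)ccc1OCc1ccccc1
A6 | alternative 3 | 4,4′-di-O-benzylprinsepiol (identical with 9) | COc1cc([C@H]2OC[C@]3(O)[C@@H](c4ccc(OCc5ccccc5)c(OC)c4)OC[C@]23O)ccc1OCc1ccccc1
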